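## Structural features

The target is a ten-membered lactone (ring atoms O, C1–C9). C1 is the carbonyl carbon, C5=C6 is an E alkene, and C9, the carbinol carbon of the lactone, carries an n-propyl chain (C10–C12). It has four stereocentres: C2 (R), alpha to the lactone carbonyl and esterified with the half ester of (2E,4E)-hexa-2,4-dienedioic acid, and the contiguous set C7 (R), C8 (S), C9 (R). In that set the C7 and C8 oxygens are syn, the C8 and C9 oxygens are anti, and the C7 hydroxyl is allylic. This pattern is that of C2–C4 of D-arabinose, so the three centres can be taken from the chiral pool and only C2 has to be made. Fragile points are the C2–H (alpha to an ester and, in any precursor with a C3=C4 vinyl group, also allylic), the dienoate with its free acid, the allylic C7–O bond under acid, and the lactone, which can open or contract onto O8. The real difficulty is closing a medium ring that contains an E alkene without losing the C2 configuration, since end-to-end closures of this size compete with dimerisation. The key step exploits the one ring bond, C4–C5, that joins an sp3 methylene (C4, two atoms from C2) to the alkenyl carbon C5. Cutting there gives a terminal vinyl group on the C1–C4 vinylglycolate and an E iodoalkene on the C5–C9 part, and no stereocentre is at stake in the closure.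

## Logic of the disconnections

**21 to 20.** No skeletal bond is cut. The O7–C and O8–C bonds of an isopropylidene acetal and the O–C bond of a tert-butyl ester are added. The diol and the free acid are the most polar and reactive groups, so they are unmasked last, by groups that fall under one acid treatment. The gain is a single final operation and neutral intermediates with O7 and O8 tied back. The forward step must cleave a trans-fused dioxolane and a tert-butyl ester while sparing the lactone, the C2 ester and the allylic C7–O bond.

**20 to 17 and 19; 19 to 18.** The acyl–O2 bond is cut, and 19 is traced to 18 by removing one tert-butyl group. The Michael-acceptor side chain then never meets a borane, zerovalent palladium or base. The ring problem and the side chain are separated, and 18 is a commodity diacid. The forward acylation must not epimerise C2, and only one carboxyl of 18 may be blocked.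

**17 to 16.** The O2–benzyl bond of a 4-methoxybenzyl ether is added. O2 must be distinguishable from O7 and O8 so that only it is acylated, and this ether is installed in the step that creates C2. The forward cleavage must be oxidative and neutral and must leave the C2–O bond intact.

**16 to 14 (through 15).** The ring bond C4–C5 is cut. It is the only sp3–sp2 ring bond that can be made by alkyl–alkenyl cross-coupling without a new stereocentre, and the alkene geometry can be fixed beforehand. The ring opens to an ester of two fragments of similar size. The forward step needs regioselective hydroboration of the C3=C4 vinyl group, retention of the E geometry, survival of C2 under base, and high dilution.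

**14 to 13 to 12.** The C5=C6 double bond is cut to a C6 aldehyde and a one-carbon iodomethylidene reagent, and the aldehyde is then masked as the diethyl dithioacetal. C6 thereby becomes C1 of a pentose, and the dithioacetal holds the chain open. The forward steps must release the aldehyde without touching the vinyl group or the benzyl ether and must give the E iodoalkene. The O9 ester serves here as the protecting group of O9, so no separate blocking group is needed.

**12 to 7 and 11.** The O9–C1 ester bond is cut. This is the convergent junction of a sugar-derived C6–C12 alcohol and a four-carbon acid. The forward acylation of a hindered secondary alcohol must not remove the doubly activated C2–H of 11.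

**11 to 9 to 8.** C1 is taken back to the alcohol oxidation level and the O–C2 bond is then cut. The racemic epoxide 8 is a bulk chemical, and one catalytic step sets C2 and installs the O2 protecting group together. The forward etherification must be branched-selective and enantioselective, and the oxidation must not let C2 epimerise.

**7 to 6 to 4 to 3 to 2 to 1.** The C10–C11 bond is cut (two-carbon nucleophile on a terminal epoxide). The epoxide is traced to the 4,5-diol, the diol to the diacetonide, and this to the dithioacetal of 1. C2, C3 and C4 of 1 become C7, C8 and C9, so three stereocentres come from the chiral pool. The forward steps must free only the terminal diol, activate only the primary hydroxyl, and never break the C4–O bond of 1.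

## Other disconnections considered

**Alternative 1:** The cut is at C1–C2 and at the C2–O ester bond together. Aldehyde A2 (C2 as the formyl carbon, E-C5=C6, C7/C8 acetonide, O9 silyl ether), acid 19 and isocyanide A3 would combine in a Passerini reaction under a chiral phosphoric acid to give A1.
- In its favour: two bonds and the C2 stereocentre form in one convergent step. The side chain arrives without any protecting group at O2, so the ether cleavage and the separate acylation of the chosen plan are not needed; on this count it is better. C2 is also never part of a doubly activated vinylglycolate, which is likewise better.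
- Against it: C2 would be set by the catalyst alone, five bonds from the nearest stereocentre, with a dienoic half ester as the acid partner, which lies at the edge of what the asymmetric variant is known to tolerate. The ring is still open after the key step. A1 would have to be desilylated at O9 and lactonised by acyl transfer from the pyridyl amide to a hindered secondary hydroxyl. That is a ten-membered end-to-end closure next to an alpha-acyloxy carbonyl, which can epimerise, shift its acyl group or be attacked in place of the amide. A2 also needs the C3–C6 segment and the E alkene built beforehand.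
- Comparison: both plans take C7–C9 from 1. The chosen plan closes the ring by an irreversible C–C coupling in which no stereocentre forms, whereas here the ring is closed by acyl transfer at the most sensitive centre. Before ring formation the step counts are comparable. After it this alternative would be about two steps shorter, provided the lactonisation works.

**Alternative 2:** The ring is traced back to lactol A5, in which C1–C6 is shared by a cyclohexane (C1–C6, tin on C5) and a tetrahydropyran (O9, C1, C6–C9). Pb(OAc)4 would form the lead alkoxide at the C1 hydroxyl, and the C1–C6 bond would break in a Grob-type fragmentation with loss of the stannyl group from C5, giving A4.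
- In its favour: there is no end-to-end cyclisation, hence no dilution and no oligomers; on ring formation it is better than the chosen plan. The E geometry follows stereospecifically from the antiperiplanar C5–Sn and C1–C6 bonds, which is equal in reliability to a preformed iodoalkene.
- Against it: A5 holds seven stereocentres, three of which (C1, C5, C6) are destroyed. C5 and C6 must be trans and must be set on a cyclohexane that already carries the C2 oxygen and the C7–C9 chain, so the direct chiral-pool mapping onto 1 is lost. Tin and lead are used in stoichiometric amounts. After the fragmentation, O2 must be desilylated and acylated, and two benzyl ethers and the tert-butyl ester must then be removed, which is a longer endgame than the chosen one.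
- Comparison: the fragmentation is better in mechanism for the medium ring, but the structure of its substrate costs far more steps and stereocontrol than precursor 14.

**Alternative 3:** The cut is at C6–C7. In A7 the E alkenyl iodide at C6 would be converted by CrCl2 with catalytic NiCl2 into an alkenylchromium species that adds to the C7 aldehyde (Nozaki–Hiyama–Kishi closure), giving A6.
- In its favour: alkenyl–aldehyde closures of this kind have a broader record for medium-ring lactones than alkyl–alkenyl Suzuki closures; on precedent it is better. The conditions are neutral, so C2 is at least as safe as in the chosen plan.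
- Against it: C7 is created during the ring closure. For an alpha-silyloxy aldehyde the Felkin–Anh preference is for the 7,8-anti product, while the target is 7,8-syn, so the outcome would depend on the ring conformation. The aldehyde of A7 is alpha-silyloxy and beta-acyloxy and can eliminate or epimerise. O7 and O8 must be differentiated, so the acetonide taken directly from 1 cannot be used. The free allylic C7 hydroxyl of A6 would need protection before the C2 ether is removed oxidatively.
- Comparison: the chosen plan forms no stereocentre in the closure and uses all three centres of 1 unchanged. This alternative trades a less precedented coupling for a stereochemical risk at C7 and more protecting-group steps.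

Key step: step 11

Assumption (step 6): the (S,S) enantiomer of the diphosphine ligand is taken to give the R ether 9, by analogy with heteroatom nucleophiles adding to butadiene monoxide. The configuration of 9 is to be confirmed, and the antipodal ligand is used without other change if the sense proves to be the reverse.

Remark on the structures: precursor 14 and product 16 carry the configuration of 21 at C2, C7, C8 and C9, so no correction is needed. The CIP label of C8 changes along the route (R in 7 and 14, S in 21) only because substituent priorities change; no bond to C8 is broken.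

## Route

Step 1
Reactants: 1 D-arabinose
Product: 2 D-arabinose diethyl dithioacetal
Conditions: EtSH, conc. HCl, 0 °C
Reagents that add atoms: ethanethiol, CCS
Why: Acid-catalysed dithioacetalisation of the aldehydo form opens the sugar to an acyclic chain; C2–C4 are not touched.

Step 2
Reactants: 2 D-arabinose diethyl dithioacetal
Product: 3 2,3:4,5-di-O-isopropylidene-D-arabinose diethyl dithioacetal
Conditions: Me2C(OMe)2, TsOH·H2O (cat.), acetone, rt
Reagents that add atoms: 2,2-dimethoxypropane, COC(C)(C)OC
Why: Thermodynamic acetal formation: the terminal 4,5-diol gives one dioxolane and the threo 2,3-diol closes to the trans-disubstituted dioxolane, which is less strained than a cis ring across the erythro 3,4-diol.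

Step 3
Reactants: 3 2,3:4,5-di-O-isopropylidene-D-arabinose diethyl dithioacetal
Product: 4 2,3-O-isopropylidene-D-arabinose diethyl dithioacetal
Conditions: AcOH–H2O (7:3), 40 °C
Reagents that add atoms: none
Why: Selective acetal hydrolysis: the terminal dioxolane opens faster than the internal trans-disubstituted one, and dithioacetals are inert to aqueous acetic acid.

Step 4
Reactants: 4 2,3-O-isopropylidene-D-arabinose diethyl dithioacetal
Product: 6 4,5-anhydro-2,3-O-isopropylidene-D-arabinose diethyl dithioacetal, via primary tosylate 5 (not isolated)
Conditions: TsCl, Bu2SnO (cat.), Et3N, CH2Cl2, 0 °C; then K2CO3, MeOH, 0 °C → rt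
Reagents that add atoms: none
Why: Tin-acetal-catalysed sulfonylation selects the primary C5 hydroxyl, and the C4 alkoxide then displaces the tosylate (intramolecular Williamson closure), so the C4–O bond and its configuration are retained; 5 is carried on at once because a dithioacetal sulfur could alkylate at C5 on standing.

Step 5
Reactants: 6 4,5-anhydro-2,3-O-isopropylidene-D-arabinose diethyl dithioacetal
Product: 7 (1R)-1-[(4R,5S)-5-[bis(ethylsulfanyl)methyl]-2,2-dimethyl-1,3-dioxolan-4-yl]butan-1-ol
Conditions: EtMgBr, CuI (10 mol%), THF, −40 → −10 °C
Reagents that add atoms: ethylmagnesium bromide, CC[Mg]Br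
Why: Copper-catalysed Grignard opening of a terminal epoxide at the unsubstituted carbon (SN2) completes the propyl chain and frees the C9 hydroxyl with the configuration inherited from C4 of 1.

Step 6
Reactants: 8 2-vinyloxirane (racemic)
Product: 9 (2R)-2-[(4-methoxyphenyl)methoxy]but-3-en-1-ol
Conditions: 4-MeOC6H4CH2OH, Pd2(dba)3·CHCl3 (1 mol%), N,N'-[(1S,2S)-cyclohexane-1,2-diyl]bis[2-(diphenylphosphanyl)benzamide] (3 mol%), Et3B (1 mol%), CH2Cl2, rt
Reagents that add atoms: 4-methoxybenzyl alcohol, COc1ccc(CO)cc1
Why: Palladium-catalysed dynamic kinetic asymmetric allylic etherification: both enantiomers of 8 ionise to interconverting π-allylpalladium alkoxides, the boron co-catalyst ties the alcohol to the alkoxide and delivers it to the internal carbon, and the chiral diphosphine selects the face, so C2 is set under ligand control.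

Step 7
Reactants: 9 (2R)-2-[(4-methoxyphenyl)methoxy]but-3-en-1-ol
Product: 11 (2R)-2-[(4-methoxyphenyl)methoxy]but-3-enoic acid, via aldehyde 10 (not isolated)
Conditions: TEMPO (cat.), PhI(OAc)2, MeCN–H2O (1:1), 0 °C → rt
Reagents that add atoms: water, O
Why: Oxoammonium-mediated oxidation of the primary alcohol; in the aqueous medium aldehyde 10 is hydrated and oxidised further before its C2–H can epimerise or the double bond can move into conjugation, and the ether and the alkene are inert to the oxidant.

Step 8
Reactants: 7 (1R)-1-[(4R,5S)-5-[bis(ethylsulfanyl)methyl]-2,2-dimethyl-1,3-dioxolan-4-yl]butan-1-ol; 11 (2R)-2-[(4-methoxyphenyl)methoxy]but-3-enoic acid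
Product: 12 (1R)-1-[(4R,5S)-5-[bis(ethylsulfanyl)methyl]-2,2-dimethyl-1,3-dioxolan-4-yl]butyl (2R)-2-[(4-methoxyphenyl)methoxy]but-3-enoate
Conditions: EDCI·HCl, DMAP (10 mol%), CH2Cl2, −20 → 0 °C
Reagents that add atoms: none
Why: Steglich esterification of the C9 hydroxyl; substoichiometric DMAP and low temperature keep the doubly activated C2–H of the acyl donor in place, and the new ester also protects O9 during the next two steps.

Step 9
Reactants: 12 (1R)-1-[(4R,5S)-5-[bis(ethylsulfanyl)methyl]-2,2-dimethyl-1,3-dioxolan-4-yl]butyl (2R)-2-[(4-methoxyphenyl)methoxy]but-3-enoate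
Product: 13 (1R)-1-[(4R,5S)-5-formyl-2,2-dimethyl-1,3-dioxolan-4-yl]butyl (2R)-2-[(4-methoxyphenyl)methoxy]but-3-enoate
Conditions: I2, NaHCO3, acetone–H2O (5:1), 0 °C
Reagents that add atoms: water, O
Why: Oxidative hydrolysis of the dithioacetal (S-iodination, thionium ion, capture by water) under bicarbonate buffer, to which the acetal, the benzyl ether and the electron-poor terminal alkene are inert; the trans-dioxolane aldehyde is the more stable C7 epimer and, with O9 acylated, cannot close to a lactol.

Step 10
Reactants: 13 (1R)-1-[(4R,5S)-5-formyl-2,2-dimethyl-1,3-dioxolan-4-yl]butyl (2R)-2-[(4-methoxyphenyl)methoxy]but-3-enoate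
Product: 14 (1R)-1-[(4R,5R)-5-[(E)-2-iodoethenyl]-2,2-dimethyl-1,3-dioxolan-4-yl]butyl (2R)-2-[(4-methoxyphenyl)methoxy]but-3-enoate
Conditions: CrCl2, CHI3, THF–1,4-dioxane (1:6), 0 °C → rt
Reagents that add atoms: iodoform, IC(I)I
Why: Takai olefination: the geminal dichromium species formed from iodoform adds to the aldehyde and the β-oxidochromium intermediate eliminates to the E iodoalkene; esters, ethers and the monosubstituted alkene (no diamine additive) are not attacked.

Step 11
Reactants: 14 (1R)-1-[(4R,5R)-5-[(E)-2-iodoethenyl]-2,2-dimethyl-1,3-dioxolan-4-yl]butyl (2R)-2-[(4-methoxyphenyl)methoxy]but-3-enoate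
Product: 16 ten-membered E-ene lactone with C2 4-methoxybenzyl ether and C7/C8 acetonide (configuration at C2, C7, C8 and C9 as in 21), via B-alkyl-9-BBN borane 15 (not isolated)
Conditions: 9-BBN (2 equiv), THF, 0 °C → rt; then syringe-pump addition (12 h) to PdCl2(dppf) (15 mol%), AsPh3 (15 mol%), K3PO4 (3 M aq., 3 equiv), THF–DMF, rt → 40 °C, about 1 mM
Reagents that add atoms: none
Why: 9-BBN adds to the monosubstituted C3=C4 alkene of 14 with boron on C4 (steric control, reinforced by the inductive effect of the allylic C2 oxygen) much faster than to the 1,2-disubstituted iodoalkene or the ester, giving 15. Zerovalent palladium formed from PdCl2(dppf) inserts into the C5–I bond with retention of the E geometry, base converts the trialkylborane into a borate, and the primary C4 group passes to palladium. Reductive elimination from the eleven-membered alkyl(alkenyl)palladacycle forms C4–C5 and the ten-membered ring; the closest known reaction type is the B-alkyl Suzuki–Miyaura macrocyclisation, which is established for larger rings and has few ten-membered cases. The ring closes irreversibly under kinetic control by an end-to-end C(sp3)–C(sp2) coupling in which the new bond lies in the ring next to the endocyclic alkene, and slow addition at high dilution lets the intramolecular transmetalation outrun oligomerisation. No stereocentre is created: the alkene geometry is fixed beforehand by the iodide, and C2, C7, C8 and C9 are carried through. The step needs anti-Markovnikov hydroboration (bulk of 9-BBN), chemoselectivity for the terminal alkene, and retention at C2; base is added only after hydroboration has removed the allylic activation of C2–H, and K3PO4 is used near room temperature. The trans-disubstituted dioxolane and the ester linkage bend the chain so that C4 and C5 come within reach.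

Step 12
Reactants: 16 ten-membered E-ene lactone with C2 4-methoxybenzyl ether and C7/C8 acetonide
Product: 17 ten-membered E-ene lactone with free C2 hydroxyl and C7/C8 acetonide (configuration as in 21)
Conditions: DDQ, CH2Cl2–pH 7 buffer (10:1), 0 °C → rt
Reagents that add atoms: none
Why: Oxidative cleavage of the electron-rich benzyl ether by hydride abstraction and hydrolysis of the resulting oxocarbenium ion; the C2–O bond is not broken, so the configuration is retained, and the allylic acetal position is far less electron-rich.

Step 13
Reactants: 18 (2E,4E)-hexa-2,4-dienedioic acid (muconic acid)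
Product: 19 (2E,4E)-6-tert-butoxy-6-oxohexa-2,4-dienoic acid
Conditions: tBuOC(=NiPr)NHiPr (1.0 equiv), THF–DMF, rt
Reagents that add atoms: O-tert-butyl-N,N'-diisopropylisourea, CC(C)N=C(OC(C)(C)C)NC(C)C
Why: Alkylation of a carboxylic acid by an O-tert-butyl isourea (protonation, then capture of the tert-butyl cation by the carboxylate); one equivalent gives the half ester statistically, unreacted 18 is removed by its insolubility in CH2Cl2 and the neutral diester by extracting 19 into aqueous NaHCO3.

Step 14
Reactants: 17 ten-membered E-ene lactone with free C2 hydroxyl and C7/C8 acetonide; 19 (2E,4E)-6-tert-butoxy-6-oxohexa-2,4-dienoic acid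
Product: 20 C2 (2E,4E)-6-tert-butoxy-6-oxohexa-2,4-dienoate of 17
Conditions: EDCI·HCl, DMAP (cat.), CH2Cl2, 0 °C
Reagents that add atoms: none
Why: Steglich acylation of the only free hydroxyl (O7 and O8 are locked in the acetal); the acyl donor has no alpha hydrogen and the C2–O bond is untouched, and catalytic DMAP at 0 °C limits epimerisation at C2.

Step 15
Reactants: 20 C2 (2E,4E)-6-tert-butoxy-6-oxohexa-2,4-dienoate of 17
Product: 21 (2E,4E)-6-oxo-6-{[(2R,7R,8S,9R,5E)-7,8-dihydroxy-9-propylnon-5-en-9-olid-2-yl]oxy}hexa-2,4-dienoic acid (CNP0476488.6)
Conditions: CF3CO2H–CH2Cl2–H2O (10:10:1), 0 °C → rt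
Reagents that add atoms: none
Why: Acidolysis: the tert-butyl ester loses isobutene through the tert-butyl cation and the dioxolane is hydrolysed through its oxocarbenium ion, while the lactone and the conjugated ester are stable to acid at this temperature.

## Compound list

1 | D-arabinose (open-chain form) | O=C[C@@H](O)[C@H](O)[C@H](O)CO | starting material
2 | D-arabinose diethyl dithioacetal | CCSC(SCC)[C@@H](O)[C@H](O)[C@H](O)CO | intermediate
3 | 2,3:4,5-di-O-isopropylidene-D-arabinose diethyl dithioacetal | CCSC(SCC)[C@H]1OC(C)(C)O[C@@H]1[C@H]2COC(C)(C)O2 | intermediate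
4 | 2,3-O-isopropylidene-D-arabinose diethyl dithioacetal | CCSC(SCC)[C@H]1OC(C)(C)O[C@@H]1[C@H](O)CO | intermediate
5 | 2,3-O-isopropylidene-5-O-(4-methylbenzenesulfonyl)-D-arabinose diethyl dithioacetal | CCSC(SCC)[C@H]1OC(C)(C)O[C@@H]1[C@H](O)COS(=O)(=O)c2ccc(C)cc2 | intermediate (not isolated)
6 | 4,5-anhydro-2,3-O-isopropylidene-D-arabinose diethyl dithioacetal | CCSC(SCC)[C@H]1OC(C)(C)O[C@@H]1[C@H]2CO2 | intermediate
7 | (1R)-1-[(4R,5S)-5-[bis(ethylsulfanyl)methyl]-2,2-dimethyl-1,3-dioxolan-4-yl]butan-1-ol | CCC[C@@H](O)[C@H]1OC(C)(C)O[C@@H]1C(SCC)SCC | intermediate
8 | 2-vinyloxirane (racemic) | C=CC1CO1 | starting material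
9 | (2R)-2-[(4-methoxyphenyl)methoxy]but-3-en-1-ol | OC[C@H](OCc1ccc(OC)cc1)C=C | intermediate
10 | (2R)-2-[(4-methoxyphenyl)methoxy]but-3-enal | O=C[C@H](OCc1ccc(OC)cc1)C=C | intermediate (not isolated)
11 | (2R)-2-[(4-methoxyphenyl)methoxy]but-3-enoic acid | OC(=O)[C@H](OCc1ccc(OC)cc1)C=C | intermediate
12 | (1R)-1-[(4R,5S)-5-[bis(ethylsulfanyl)methyl]-2,2-dimethyl-1,3-dioxolan-4-yl]butyl (2R)-2-[(4-methoxyphenyl)methoxy]but-3-enoate | CCC[C@@H](OC(=O)[C@H](OCc1ccc(OC)cc1)C=C)[C@H]1OC(C)(C)O[C@@H]1C(SCC)SCC | intermediate
13 | (1R)-1-[(4R,5S)-5-formyl-2,2-dimethyl-1,3-dioxolan-4-yl]butyl (2R)-2-[(4-methoxyphenyl)methoxy]but-3-enoate | CCC[C@@H](OC(=O)[C@H](OCc1ccc(OC)cc1)C=C)[C@H]1OC(C)(C)O[C@@H]1C=O | intermediate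
14 | (1R)-1-[(4R,5R)-5-[(E)-2-iodoethenyl]-2,2-dimethyl-1,3-dioxolan-4-yl]butyl (2R)-2-[(4-methoxyphenyl)methoxy]but-3-enoate (key-step precursor) | CCC[C@@H](OC(=O)[C@H](OCc1ccc(OC)cc1)C=C)[C@H]1OC(C)(C)O[C@@H]1/C=C/I | intermediate
15 | ester 14 with the vinyl group converted into a 2-(9-borabicyclo[3.3.1]nonan-9-yl)ethyl group (boron on C4) | CCC[C@@H](OC(=O)[C@H](OCc1ccc(OC)cc1)CCB2C3CCCC2CCC3)[C@H]1OC(C)(C)O[C@@H]1/C=C/I | intermediate (not isolated)
16 | ten-membered E-ene lactone, C2 4-methoxybenzyl ether, C7/C8 acetonide (key-step product) | CCC[C@H]1OC(=O)[C@H](OCc2ccc(OC)cc2)CC/C=C/[C@H]3OC(C)(C)O[C@H]13 | intermediate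
17 | ten-membered E-ene lactone, free C2 hydroxyl, C7/C8 acetonide | CCC[C@H]1OC(=O)[C@H](O)CC/C=C/[C@H]3OC(C)(C)O[C@H]13 | intermediate
18 | (2E,4E)-hexa-2,4-dienedioic acid (muconic acid) | OC(=O)/C=C/C=C/C(=O)O | starting material
19 | (2E,4E)-6-tert-butoxy-6-oxohexa-2,4-dienoic acid | OC(=O)/C=C/C=C/C(=O)OC(C)(C)C | intermediate
20 | C2 (2E,4E)-6-tert-butoxy-6-oxohexa-2,4-dienoate of lactone 17 | CCC[C@H]1OC(=O)[C@H](OC(=O)/C=C/C=C/C(=O)OC(C)(C)C)CC/C=C/[C@H]3OC(C)(C)O[C@H]13 | intermediate
21 | (2R,7R,8S,9R,5E)-lactone with C2 O-[(2E,4E)-5-carboxypenta-2,4-dienoyl] group, free C7 and C8 hydroxyls and C9 propyl (CNP0476488.6) | CCC[C@H]1OC(=O)[C@H](OC(=O)/C=C/C=C/C(=O)O)CC/C=C/[C@@H](O)[C@@H]1O | target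

## Step count and least certain steps

Total: 15 steps. Longest linear sequence: 12 steps (steps 1–5, 8–12, 14, 15).

**Step 11 (key step).** Most likely to go wrong: intermolecular coupling outruns ring closure and gives oligomers, because the closing reductive elimination passes through a strained eleven-membered palladacycle that holds an E alkene and a trans-fused dioxolane. Loss of boron from 15 by protonation, β-hydride elimination after transmetalation, and slow base-induced epimerisation at C2 over the long addition are further risks.

Fallback: the same C4–C5 bond is formed between two molecules and the ring is closed at the O9–C1 ester bond. It sets out from 7 and 11 and comes back at 16.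
- 7 is silylated (tBuMe2SiOTf, 2,6-lutidine) to the silyl ether F1.
- I2/NaHCO3 releases the aldehyde F2, and CrCl2/CHI3 gives the silyl-protected E iodoalkene F3.
- 11 is converted with Me3SiCHN2 in MeOH–toluene into the methyl ester F4.
- The 9-BBN adduct of F4 is coupled with F3 (PdCl2(dppf), AsPh3, Cs2CO3, DMF–THF–H2O) to the open-chain ester F5.
- LiOH gives the acid F6, and Bu4NF gives the hydroxy acid F7.
- F7 is lactonised under Yamaguchi conditions (2,4,6-trichlorobenzoyl chloride, Et3N, then DMAP, toluene, high dilution) to 16.

**Step 8.** Most likely to go wrong: loss of the C2–H of the activated acyl donor under base, leading to racemisation or to migration of the C3=C4 double bond into conjugation. The slow acylation of a hindered secondary alcohol, which also favours N-acylurea formation, makes this worse.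

Fallback: the alkene is masked during the acylation. It sets out from 7 and comes back at 12.
- Commercial (R)-3-hydroxydihydrofuran-2(3H)-one is etherified with 4-methoxybenzyl 2,2,2-trichloroacetimidate (cat. camphorsulfonic acid) to the lactone F8.
- Sodium benzeneselenolate (PhSeSePh, NaBH4, DMF, heat) opens F8 at C4 to the selenide acid F9.
- F9 is esterified with 7 (EDCI, DMAP) to the selenide ester F10.
- H2O2 (1.1 equiv, pyridine, CH2Cl2, 0 °C → rt) oxidises selenium, which reacts much faster than the dithioacetal sulfur, and syn elimination of the selenoxide gives 12.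

**Step 10.** Most likely to go wrong: incomplete E selectivity in the olefination of an alpha-alkoxy aldehyde, with geometric isomers that are hard to separate, and partial epimerisation at C7 by the Lewis-acidic chromium salts.

Fallback: the E geometry is set by syn hydrometalation of an alkyne. It sets out from 7 and comes back at 14.
- 7 is taken to the silyl ether F1 and the aldehyde F2 as above.
- Dimethyl (1-diazo-2-oxopropyl)phosphonate with K2CO3 in MeOH (Ohira–Bestmann) gives the terminal alkyne F11.
- Cp2Zr(H)Cl followed by I2 gives the E iodoalkene F3.
- Bu4NF gives the iodo alcohol F12, which is esterified with 11 (EDCI, DMAP) to 14.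

**Step 6.** Most likely to go wrong: insufficient enantioselection or the opposite sense of induction, and leakage to the linear 1,4-adduct.

Fallback: the stereocentre is taken from a kinetic resolution. It sets out from 8 and comes back at 9.
- Hydrolytic kinetic resolution of 8 with 0.45 equiv of water and (S,S)-(salen)Co(OAc) (trivalent cobalt; salen = N,N'-bis(3,5-di-tert-butylsalicylidene)cyclohexane-1,2-diamine dianion) gives the diol F13. Water attacks the terminal carbon, so C2 is not touched.
- 4-Methoxybenzaldehyde dimethyl acetal with pyridinium tosylate gives the benzylidene acetal F14.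
- iBu2AlH (CH2Cl2, −78 → 0 °C) opens F14 at the less hindered oxygen, leaving the ether on the secondary oxygen, and gives 9.

## Further compounds

F1 | step 11 | tert-butyldimethylsilyl ether of 7 | CCC[C@@H](O[Si](C)(C)C(C)(C)C)[C@H]1OC(C)(C)O[C@@H]1C(SCC)SCC
F2 | step 11 | aldehyde from F1 (C6 formyl, C9 silyl ether, C7/C8 acetonide) | CCC[C@@H](O[Si](C)(C)C(C)(C)C)[C@H]1OC(C)(C)O[C@@H]1C=O
F3 | step 11 | silyl-protected E iodoalkene | CCC[C@@H](O[Si](C)(C)C(C)(C)C)[C@H]1OC(C)(C)O[C@@H]1/C=C/I
F4 | step 11 | methyl (2R)-2-[(4-methoxyphenyl)methoxy]but-3-enoate | COC(=O)[C@H](OCc1ccc(OC)cc1)C=C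
F5 | step 11 | open-chain methyl ester with the C4–C5 bond formed (C2 4-methoxybenzyl ether, E-C5=C6, C7/C8 acetonide, C9 silyl ether) | CCC[C@@H](O[Si](C)(C)C(C)(C)C)[C@H]1OC(C)(C)O[C@@H]1/C=C/CC[C@@H](OCc1ccc(OC)cc1)C(=O)OC
F6 | step 11 | carboxylic acid from F5 (C9 silyl ether) | CCC[C@@H](O[Si](C)(C)C(C)(C)C)[C@H]1OC(C)(C)O[C@@H]1/C=C/CC[C@@H](OCc1ccc(OC)cc1)C(=O)O
F7 | step 11 | hydroxy acid (free C9 hydroxyl and C1 acid) | CCC[C@@H](O)[C@H]1OC(C)(C)O[C@@H]1/C=C/CC[C@@H](OCc1ccc(OC)cc1)C(=O)O
F8 | step 8 | (3R)-3-[(4-methoxyphenyl)methoxy]dihydrofuran-2(3H)-one | O=C1[C@H](OCc2ccc(OC)cc2)CCO1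
F9 | step 8 | (2R)-2-[(4-methoxyphenyl)methoxy]-4-(phenylselanyl)butanoic acid | OC(=O)[C@H](OCc1ccc(OC)cc1)CC[Se]c1ccccc1
F10 | step 8 | ester of 7 with F9 | CCC[C@@H](OC(=O)[C@H](OCc1ccc(OC)cc1)CC[Se]c1ccccc1)[C@H]1OC(C)(C)O[C@@H]1C(SCC)SCC
F11 | step 10 | terminal alkyne from F2 (C9 silyl ether, C7/C8 acetonide) | CCC[C@@H](O[Si](C)(C)C(C)(C)C)[C@H]1OC(C)(C)O[C@@H]1C#C
F12 | step 10 | iodo alcohol (E iodoalkene, free C9 hydroxyl, C7/C8 acetonide) | CCC[C@@H](O)[C@H]1OC(C)(C)O[C@@H]1/C=C/I
F13 | step 6 | (2R)-but-3-ene-1,2-diol | OC[C@H](O)C=C
F14 | step 6 | (4R)-2-(4-methoxyphenyl)-4-vinyl-1,3-dioxolane (mixture at the acetal carbon) | COc1ccc(cc1)C1OC[C@@H](C=C)O1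
A1 | alternative 1 | alpha-acyloxy N-(6-bromopyridin-2-yl) amide carrying the full side chain | CCC[C@@H](O[Si](C)(C)C(C)(C)C)[C@H]1OC(C)(C)O[C@@H]1/C=C/CC[C@@H](OC(=O)/C=C/C=C/C(=O)OC(C)(C)C)C(=O)Nc1cccc(Br)n1
A2 | alternative 1 | C2 aldehyde of the C2–C12 chain (E-C5=C6, C7/C8 acetonide, C9 silyl ether) | CCC[C@@H](O[Si](C)(C)C(C)(C)C)[C@H]1OC(C)(C)O[C@@H]1/C=C/CCC=O
A3 | alternative 1 | 2-bromo-6-isocyanopyridine | [C-]#[N+]c1cccc(Br)n1
A4 | alternative 2 | ten-membered E-ene lactone (C2 silyl ether, C7 and C8 4-methoxybenzyl ethers) | CCC[C@H]1OC(=O)[C@H](O[Si](C)(C)C(C)(C)C)CC/C=C/[C@@H](OCc2ccc(OC)cc2)[C@@H]1OCc3ccc(OC)cc3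
A5 | alternative 2 | trans-fused bicyclic lactol with C5 tributylstannyl trans to the C6–C7 bond | CCC[C@H]1O[C@@]2(O)[C@H](O[Si](C)(C)C(C)(C)C)CC[C@@H]([Sn](CCCC)(CCCC)CCCC)[C@@H]2[C@@H](OCc3ccc(OC)cc3)[C@@H]1OCc4ccc(OC)cc4
A6 | alternative 3 | ten-membered E-ene lactone with free C7 hydroxyl (C2 4-methoxybenzyl ether, C8 silyl ether) | CCC[C@H]1OC(=O)[C@H](OCc2ccc(OC)cc2)CC/C=C/[C@@H](O)[C@@H]1O[Si](C)(C)C(C)(C)C
A7 | alternative 3 | open-chain iodo aldehyde (E-6-iodohex-5-enoate at O9, C8 silyl ether, C7 formyl) | CCC[C@@H](OC(=O)[C@H](OCc1ccc(OC)cc1)CC/C=C/I)[C@@H](O[Si](C)(C)C(C)(C)C)C=O
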